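## Plan

Numbering: C1 = CO2H, C2 = stereocentre, C3 = CH2, C4 = ketone carbon. The ring is C1'–C6' with the acyl group on C1' and OH on C2' and C5'. The side chain is C1''–C9'' with alkenes C3''=C4'' and C7''=C8''.
Cuts, in order: C4–C1' (the aryl ketone read as the O→C acyl-shift isomer of an aryl ester); C4(=O)–O(C2') (hydroquinone + 2-alkylsuccinic anhydride); C2–C3 (enolate + bromoacetate); C1''–C2'' (allyl + geranyl).
Forward: geranyl bromide + allyl Grignard → C13 acid → N-acyl oxazolidinone → C2–C3 alkylation → diacid → anhydride (temporary ring), opened at C4 by hydroquinone → photochemical O→C acyl shift. No ring of the target is built, because the benzene ring is bought as hydroquinone.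
Stereochemistry: the E alkene C3''=C4'' comes with geranyl bromide. C2 (S) is set by alkylation under control of (R)-4-benzyloxazolidin-2-one and is not touched afterwards.
Enabling feature: the chelated unit O=C4–C1'=C2'–OH sits on a 1,4-dioxygenated benzene ring. The C2' oxygen can carry the C4 acyl group as an ester tether that stays in the target, C5'–OH blocks the position para to it, and the two ortho carbons of the ester are equivalent.
Pay-off: neither phenol nor the acid needs a protecting group, and the last step is a pure isomerisation.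

Key step: step 8

Assumption: commercial geranyl bromide of high E purity is used, so the C3''=C4'' geometry is bought and only has to be preserved.

## Route

Step 1
Reactants: 1 geranyl bromide; 2 allylmagnesium bromide
Product: 3 (5E)-6,10-dimethylundeca-1,5,9-triene
Conditions: 2 (1.0 M in Et2O, 1.3 equiv), THF, 0 °C to rt; aq NH4Cl
Reagents that add atoms: none
Why: Uncatalysed allyl–allyl Grignard coupling, in which the symmetrical allyl nucleophile should displace the primary allylic bromide mainly in the SN2 sense because the γ-terminus of 1 is fully substituted, so the E alkene of 1 is carried over unchanged.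

Step 2
Reactants: 3 (5E)-6,10-dimethylundeca-1,5,9-triene
Product: 5 (5E)-6,10-dimethylundeca-5,9-dien-1-ol, via B-alkyl-9-BBN adduct 4 (not isolated)
Conditions: 9-BBN (0.5 M in THF, 1.05 equiv), 0 °C to rt; then 3 M NaOH, 30% H2O2, 0 °C to rt
Reagents that add atoms: hydrogen peroxide, OO (the hydroxyl oxygen); 9-BBN-H, [H]B1C2CCCC1CCC2 (boron and its ring stay only in intermediate 4)
Why: Brown hydroboration–oxidation, in which bulky 9-BBN adds anti-Markovnikov to the monosubstituted terminal alkene far faster than to the two trisubstituted alkenes, and alkaline peroxide then replaces boron by hydroxyl.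

Step 3
Reactants: 5 (5E)-6,10-dimethylundeca-5,9-dien-1-ol
Product: 7 (5E)-6,10-dimethylundeca-5,9-dienoic acid, via aldehyde 6 (not isolated)
Conditions: TEMPO (0.2 equiv), PhI(OAc)2 (2.2 equiv), MeCN/H2O 1:1, rt
Reagents that add atoms: water, O
Why: Oxoammonium (TEMPO/PhI(OAc)2) oxidation in aqueous acetonitrile takes the primary alcohol through aldehyde 6 and its hydrate to the acid under near-neutral conditions that leave isolated trisubstituted alkenes alone.

Step 4
Reactants: 7 (5E)-6,10-dimethylundeca-5,9-dienoic acid; 8 (R)-4-benzyl-1,3-oxazolidin-2-one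
Product: 10 (4R)-4-benzyl-3-[(5E)-6,10-dimethylundeca-5,9-dienoyl]-1,3-oxazolidin-2-one, via mixed pivalic anhydride 9 (not isolated)
Conditions: PivCl, Et3N (2.5 equiv), THF, −20 °C; then LiCl, 8, −20 °C to rt
Reagents that add atoms: pivaloyl chloride, CC(C)(C)C(=O)Cl (its acyl group stays only in intermediate 9)
Why: Mixed-anhydride N-acylation of an oxazolidinone, in which the LiCl/Et3N-activated carbamate nitrogen attacks the unhindered carbonyl of 9 rather than the pivaloyl carbonyl, so neither an acid chloride nor butyllithium is needed.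

Step 5
Reactants: 10 (4R)-4-benzyl-3-[(5E)-6,10-dimethylundeca-5,9-dienoyl]-1,3-oxazolidin-2-one; 11 benzyl bromoacetate
Product: 13 benzyl (3S,6E)-3-{[(4R)-4-benzyl-2-oxo-1,3-oxazolidin-3-yl]carbonyl}-7,11-dimethyldodeca-6,10-dienoate, via sodium Z-enolate 12 (not isolated)
Conditions: NaHMDS (1.1 equiv), THF, −78 °C; 11 (2 equiv), −78 to −40 °C; aq NH4Cl
Reagents that add atoms: NaHMDS, C[Si](C)(C)[N-][Si](C)(C)C.[Na+] (its sodium stays only in intermediate 12)
Why: Evans asymmetric alkylation, in which the sodium-chelated Z-enolate 12 is shielded on one face by the C4 benzyl group of the (R)-auxiliary, so the reactive α-bromo ester enters from the opposite face and sets C2 as S, the sense established for bromoacetate alkylations with this auxiliary class.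

Step 6
Reactants: 13 benzyl (3S,6E)-3-{[(4R)-4-benzyl-2-oxo-1,3-oxazolidin-3-yl]carbonyl}-7,11-dimethyldodeca-6,10-dienoate
Product: 16 (2S)-2-[(3E)-4,8-dimethylnona-3,7-dien-1-yl]butanedioic acid, via peroxy acid 14 (not isolated), via monobenzyl ester 15 (not isolated)
Conditions: LiOH, 30% H2O2, THF/H2O 3:1, 0 °C; aq Na2SO3; then LiOH, rt; neutrals extracted with CH2Cl2, then 1 M HCl to pH 2
Reagents that add atoms: hydrogen peroxide, OO; lithium hydroxide, [Li+].[OH-]
Why: Hydroperoxide attacks the exocyclic imide carbonyl selectively (standard LiOOH auxiliary cleavage), sulfite reduces peroxy acid 14 to 15, and saponification of the unhindered benzyl ester then runs on a substrate whose C2–H is deactivated by the adjacent carboxylate, so C2 should not epimerise.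

Step 7
Reactants: 16 (2S)-2-[(3E)-4,8-dimethylnona-3,7-dien-1-yl]butanedioic acid; 17 hydroquinone
Product: 19 (2S)-2-[(3E)-4,8-dimethylnona-3,7-dien-1-yl]-4-(4-hydroxyphenoxy)-4-oxobutanoic acid, via cyclic anhydride 18 (not isolated)
Conditions: DCC (1.0 equiv), THF, 0 °C to rt, urea filtered off; then 17 (5 equiv), DMAP (0.1 equiv), THF, rt; dilute HCl wash, product kept un-ionised
Reagents that add atoms: none
Why: Carbodiimide dehydration closes the five-membered anhydride 18 as a temporary ring that activates the acid, and DMAP-catalysed acylation of the phenol (steric control as in other openings of 2-alkylsuccinic anhydrides) should occur at the CH2-flanked C4 carbonyl and free the C1 acid in the same event, while the excess of 17 holds the reaction at the monoester.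

Step 8
Reactants: 19 (2S)-2-[(3E)-4,8-dimethylnona-3,7-dien-1-yl]-4-(4-hydroxyphenoxy)-4-oxobutanoic acid
Product: 22 (2S)-4-(2,5-dihydroxyphenyl)-2-[(3E)-4,8-dimethylnona-3,7-dien-1-yl]-4-oxobutanoic acid (target), via caged radical pair 20 (not isolated), via ortho-acyl cyclohexadienone 21 (not isolated)
Conditions: hν (254 nm, low-pressure Hg lamp, quartz or FEP flow coil), degassed MeCN (ca. 5 mM), rt; run to partial conversion, recovered 19 recycled
Reagents that add atoms: none
Why: Excitation of the aryl ester chromophore at 254 nm, where the isolated alkenes are transparent, cleaves the ArO–C4(=O) bond from the singlet state to the caged acyl/4-hydroxyphenoxyl pair 20, which recombines at a carbon ortho to the phenoxyl oxygen to give dienone 21, and 21 tautomerises to the hydrogen-bonded 2-acylhydroquinone 22. The closest known reaction type is the photo-Fries rearrangement of 4-oxygenated phenyl alkanoates to 2-acyl-4-oxygenated phenols. No ring is closed and no stereocentre is made, since the sp3 ring carbon of 21 is erased on enolisation and C2 lies β to the acyl radical centre and meets neither acid nor base. Regioselectivity is secured by the substrate, because the para position carries C5'–OH (recombination there cannot rearomatise and reverts) and the two ortho positions are equivalent, so only the 2,5-dihydroxyphenyl ketone can arise. Chemoselectivity rests on rates, because in-cage recombination should outrun 6-exo attack of the C4 acyl radical on C3''=C4'', decarbonylation of a primary-alkyl acyl radical and cage escape, all of which are slower by orders of magnitude. The product dissipates light by excited-state proton transfer within its O–H···O=C chelate, which should protect it from Norrish cleavage and keep it from sensitising E/Z isomerisation, at the price of an inner-filter effect that dilute flow irradiation is meant to counter.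

## Compound list

1 | geranyl bromide, (2E)-1-bromo-3,7-dimethylocta-2,6-diene | CC(C)=CCC/C(C)=C/CBr | starting material
2 | allylmagnesium bromide | C=CC[Mg]Br | starting material
3 | (5E)-6,10-dimethylundeca-1,5,9-triene | CC(C)=CCC/C(C)=C/CCC=C | intermediate
4 | 9-[(5E)-6,10-dimethylundeca-5,9-dien-1-yl]-9-borabicyclo[3.3.1]nonane, formed in the flask | CC(C)=CCC/C(C)=C/CCCCB1C2CCCC1CCC2 | intermediate
5 | (5E)-6,10-dimethylundeca-5,9-dien-1-ol | CC(C)=CCC/C(C)=C/CCCCO | intermediate
6 | (5E)-6,10-dimethylundeca-5,9-dienal, formed in the flask | CC(C)=CCC/C(C)=C/CCCC=O | intermediate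
7 | (5E)-6,10-dimethylundeca-5,9-dienoic acid | CC(C)=CCC/C(C)=C/CCCC(=O)O | intermediate
8 | (R)-4-benzyl-1,3-oxazolidin-2-one | O=C1N[C@H](Cc2ccccc2)CO1 | starting material
9 | (5E)-6,10-dimethylundeca-5,9-dienoic pivalic anhydride, formed in the flask | CC(C)=CCC/C(C)=C/CCCC(=O)OC(=O)C(C)(C)C | intermediate
10 | (4R)-4-benzyl-3-[(5E)-6,10-dimethylundeca-5,9-dienoyl]-1,3-oxazolidin-2-one | CC(C)=CCC/C(C)=C/CCCC(=O)N1[C@H](Cc2ccccc2)COC1=O | intermediate
11 | benzyl bromoacetate | O=C(CBr)OCc1ccccc1 | starting material
12 | sodium Z-enolate of 10, formed in the flask | CC(C)=CCC/C(C)=C/CC/C=C(\[O-])N1[C@H](Cc2ccccc2)COC1=O.[Na+] | intermediate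
13 | benzyl (3S,6E)-3-{[(4R)-4-benzyl-2-oxo-1,3-oxazolidin-3-yl]carbonyl}-7,11-dimethyldodeca-6,10-dienoate | CC(C)=CCC/C(C)=C/CC[C@@H](CC(=O)OCc1ccccc1)C(=O)N1[C@H](Cc2ccccc2)COC1=O | intermediate
14 | (2S)-4-(benzyloxy)-2-[(3E)-4,8-dimethylnona-3,7-dien-1-yl]-4-oxobutaneperoxoic acid, formed in the flask | CC(C)=CCC/C(C)=C/CC[C@@H](CC(=O)OCc1ccccc1)C(=O)OO | intermediate
15 | (2S)-4-(benzyloxy)-2-[(3E)-4,8-dimethylnona-3,7-dien-1-yl]-4-oxobutanoic acid, formed in the flask | CC(C)=CCC/C(C)=C/CC[C@@H](CC(=O)OCc1ccccc1)C(=O)O | intermediate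
16 | (2S)-2-[(3E)-4,8-dimethylnona-3,7-dien-1-yl]butanedioic acid | CC(C)=CCC/C(C)=C/CC[C@@H](CC(=O)O)C(=O)O | intermediate
17 | hydroquinone | Oc1ccc(O)cc1 | starting material
18 | (3S)-3-[(3E)-4,8-dimethylnona-3,7-dien-1-yl]oxolane-2,5-dione, formed in the flask | CC(C)=CCC/C(C)=C/CC[C@H]1CC(=O)OC1=O | intermediate
19 | (2S)-2-[(3E)-4,8-dimethylnona-3,7-dien-1-yl]-4-(4-hydroxyphenoxy)-4-oxobutanoic acid | CC(C)=CCC/C(C)=C/CC[C@@H](CC(=O)Oc1ccc(O)cc1)C(=O)O | intermediate
20 | caged pair of the C4 acyl radical and the 4-hydroxyphenoxyl radical, formed in the flask | CC(C)=CCC/C(C)=C/CC[C@@H](C[C]=O)C(=O)O.[O]c1ccc(O)cc1 | intermediate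
21 | (2S)-2-[(3E)-4,8-dimethylnona-3,7-dien-1-yl]-4-(3-hydroxy-6-oxocyclohexa-2,4-dien-1-yl)-4-oxobutanoic acid (ring sp3 carbon undefined), formed in the flask | CC(C)=CCC/C(C)=C/CC[C@@H](CC(=O)C1C=C(O)C=CC1=O)C(=O)O | intermediate
22 | (2S)-4-(2,5-dihydroxyphenyl)-2-[(3E)-4,8-dimethylnona-3,7-dien-1-yl]-4-oxobutanoic acid | CC(C)=CCC/C(C)=C/CC[C@@H](CC(=O)c1cc(O)ccc1O)C(=O)O | target

## Step count and risks

Total step count: 8. Longest linear sequence: 8 steps, from geranyl bromide 1.

**Step 8.**
- What may go wrong: the radical pair may escape from the solvent cage, with loss of the acyl group from the arene. The reaction may stall because the product absorbs the light. Light may also scramble the C3''=C4'' geometry.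
- Fallback: a polar aryl-metal acylation replaces the photochemical shift. It sets out from 17 and 18 and comes back at 22.
- Hydroquinone 17 is treated with MOMCl and i-Pr2NEt in CH2Cl2 to give 1,4-bis(methoxymethoxy)benzene F1.
- Ortho-lithiation with n-BuLi in THF at 0 °C gives [2,5-bis(methoxymethoxy)phenyl]lithium F2.
- F2 is added slowly to anhydride 18, here isolated by filtration and evaporation, in THF at −78 °C. Attack at the less hindered C4 carbonyl should give the bis-MOM keto acid F3.
- 2 M HCl in THF at 40 °C then removes both acetals and should give 22.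

**Step 7.**
- What may go wrong: the phenol may attack the C1 carbonyl, or hydroquinone may be acylated twice. The ring opening may reverse through participation of the C1 carboxylate. Base may epimerise C2 at the anhydride stage.
- Fallback: the two carboxyl groups are told apart by orthogonal esters, and no anhydride is used. It sets out from 10 and comes back at 19.
- Enolate 12, made from 10 as in step 5, is alkylated with tert-butyl bromoacetate to give the tert-butyl ester imide F4.
- Lithium allyloxide (allyl alcohol, n-BuLi, THF, 0 °C) displaces the auxiliary to give the 1-allyl 4-tert-butyl diester F5.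
- TMSOTf and 2,6-lutidine in CH2Cl2, followed by aqueous work-up, cleave only the tert-butyl ester to give the C4 acid allyl ester F6.
- EDC and DMAP with excess 17 give the 1-allyl 4-(4-hydroxyphenyl) diester F7.
- Pd(PPh3)4 with PhSiH3 in CH2Cl2 removes the allyl group under neutral conditions and should give 19 as a single regioisomer.

**Step 1.**
- What may go wrong: SN2′ attack at the tertiary allylic terminus and Wurtz-type homocoupling would give hydrocarbon isomers that are hard to separate.
- Fallback: the C3 unit is brought in at the aldehyde oxidation level by copper catalysis, so no hydroboration is needed. It sets out from 1 and comes back at 7.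
- Bromide 1 is coupled with commercial (1,3-dioxan-2-ylethyl)magnesium bromide under Li2CuCl4 catalysis in THF at −10 °C to rt, giving the dioxane acetal F8.
- Aqueous oxalic acid in THF at 50 °C releases aldehyde 6, which is isolated here.
- Pinnick oxidation (NaClO2, NaH2PO4, 2-methyl-2-butene, t-BuOH/H2O) should then give 7.

Further compounds
F1 | step 8 | 1,4-bis(methoxymethoxy)benzene | COCOc1ccc(OCOC)cc1
F2 | step 8 | [2,5-bis(methoxymethoxy)phenyl]lithium | [Li]c1cc(OCOC)ccc1OCOC
F3 | step 8 | (2S)-4-[2,5-bis(methoxymethoxy)phenyl]-2-[(3E)-4,8-dimethylnona-3,7-dien-1-yl]-4-oxobutanoic acid | CC(C)=CCC/C(C)=C/CC[C@@H](CC(=O)c1cc(OCOC)ccc1OCOC)C(=O)O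
F4 | step 7 | tert-butyl (3S,6E)-3-{[(4R)-4-benzyl-2-oxo-1,3-oxazolidin-3-yl]carbonyl}-7,11-dimethyldodeca-6,10-dienoate | CC(C)=CCC/C(C)=C/CC[C@@H](CC(=O)OC(C)(C)C)C(=O)N1[C@H](Cc2ccccc2)COC1=O
F5 | step 7 | 1-allyl 4-tert-butyl (2S)-2-[(3E)-4,8-dimethylnona-3,7-dien-1-yl]butanedioate | CC(C)=CCC/C(C)=C/CC[C@@H](CC(=O)OC(C)(C)C)C(=O)OCC=C
F6 | step 7 | (3S,6E)-3-[(allyloxy)carbonyl]-7,11-dimethyldodeca-6,10-dienoic acid | CC(C)=CCC/C(C)=C/CC[C@@H](CC(=O)O)C(=O)OCC=C
F7 | step 7 | 1-allyl 4-(4-hydroxyphenyl) (2S)-2-[(3E)-4,8-dimethylnona-3,7-dien-1-yl]butanedioate | CC(C)=CCC/C(C)=C/CC[C@@H](CC(=O)Oc1ccc(O)cc1)C(=O)OCC=C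
F8 | step 1 | 2-[(4E)-5,9-dimethyldeca-4,8-dien-1-yl]-1,3-dioxane | CC(C)=CCC/C(C)=C/CCCC1OCCCO1
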